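Hydrindane numbering is used for rings B and C: C1 is the carbinol of ring C, C3a and C7a the ring fusion, C4 the carbinol of ring B, C6 the spiro carbon. Ring A carries primed locants: C1' = C6, C2' and C6' the flanking carbonyls, C3' the acylated carbon, C4' the enol carbon, C5' the diprenylated carbon. β is the face of H-3a, α the face of H-7a.

## The problem

Target 22 is a spiro compound: ring A, an enolised 2-acylcyclohexane-1,3,5-trione with two prenyl groups on C5' and a 3-methylbutanoyl group on C3', shares one carbon with C6 of a trans-fused hydrindane (ring B six-membered, ring C five-membered) that bears tertiary methyl carbinols at C1 and C4. There are five stereocentres: C1, C3a, C7a, C4 and C6. C6 is stereogenic only because its two ring A carbonyls differ (C2' lies next to the acylated carbon, C6' next to the diprenylated one), so it has to be set by telling apart two carboxyl carbons that start out identical. A relay is available: C3a can set C7a (trans), C7a can set C1 (attack anti to the side chain), the trans ring fusion fixes the chair of ring B and so can set C4, and the C4 oxygen, 1,3-diaxial to one C6 carbonyl, can set C6. The groups that limit the order of events are the two tertiary alcohols, the prenyl alkenes and the triketone. The C1 hydroxyl is cis to the C7 arm and would lactonise onto a C6 ester while ring B is open; the prenyl alkenes cyclise onto the enol in acid and do not survive ozone; the triketone is a vinylogous acid that alkylates on oxygen as well as carbon. The feature that invites the key step is C5: it lies between C4, a former carbonyl carbon, and C6, which carries two carbonyl groups, so the C4–C5 bond joins two acceptor positions. Reversing the polarity of C5 (a metallated CH2 on a C6 malonate, a homoenolate) lets it add to a C4 methyl ketone, and the new C4 alkoxide can then take the one ester that is syn-axial to it.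

## Retrosynthesis

**22 to 20.** The two C5'–CH2 bonds to the prenyl groups are cut first. The prenyl alkenes would not survive ozonolysis or iodide chemistry, and C5' is the only ring A carbon with two acidic hydrogens, since C3' is already a tricarbonyl methine. Triketone diol 20 is ten carbons smaller. The forward reaction must alkylate twice on carbon and not on oxygen.

**20 to 18.** Ring A is opened at C2'–C3'. Cutting here, and not at a bond to C6, keeps the quaternary spiro carbon intact and turns C2' into the carbonyl of a five-membered lactone to the C4 oxygen. In triketone lactone 18 that lactone is both the activated acyl group for a Dieckmann closure and the carrier of stereochemistry: the carbonyl syn to the C4 oxygen becomes C2', so the C4 configuration is translated into the spiro configuration. The forward reaction needs C3' as the nucleophile; the silyl ether on the C1 oxygen is removed in the same operation through the silylated triketone 19.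

**18 to 15 and 16.** The C5'–C6' bond is cut to acid chloride 15 and the terminal carbanion of the dianion 17 of 6-methylheptane-2,4-dione 16, which brings in C3' to C5' and the whole acyl side chain in one piece. 15 comes from acid 14, and 14 from lactone methyl ester 13 by demethylation. The ester that stayed free is anti to the C4 oxygen and is exactly the one that must become C6'. A methyl ester and a lactone with a tertiary alkyl oxygen are told apart by SN2 attack at the methyl group.

**13 to 10 (key disconnection).** The C4–C5 bond and the lactone C–O bond are cut together. This leaves iodomethyl malonate 10, in which C6 is not yet stereogenic, C5 is an iodomethyl group and C4 is a methyl ketone. Neighbouring cuts compare badly: C5–C6 would need alkylation by a neopentyl-type electrophile next to a tertiary carbinol, and C3a–C4 or C7–C7a would break into ring C. The forward reaction must make the ring, choose the C4 face and choose one of two identical esters. The alkylsamarium 11 and the alkoxide 12 are its intermediates.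

**10 to 9 to 8.** C5 is removed (C5–C6, alkylation of the malonate with diiodomethane) and the C4 ketone is traced to an isopropenyl group. Ozonolysis is placed before the iodide is introduced because alkyl iodides are oxidised by ozone. 8 then holds only a malonate C–H, an alkene and a silyl ether.

**8 to 7 to 6.** The silyl group is removed and the C1–CH3 bond is cut to cyclopentanone 6. The triethylsilyl ether is there for two reasons: the C1 hydroxyl is cis to the arm that carries the malonate and would close a δ-lactone, and it would protonate the carbanion of step 7. The methyl addition must come from the face anti to the C7a side chain.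

**6 to 3, 4 and 2.** The C3a–isopropenyl and C7a–C7 bonds are cut in one operation: conjugate addition of isopropenylmagnesium bromide 4 to cyclopent-2-en-1-one 3 and trapping of the regiodefined enolate 5 with dimethyl methylenemalonate 2, made from dimethyl malonate 1. This sets the absolute configuration at C3a by catalysis and the trans arms by the trapping.

## Roads not taken

**Alternative 1:** both arms are added to an intact cyclopentene (cuts at C7–C7a and C3a–C4). (R)-Linalool A1 would give, by ring-closing metathesis and silylation, the (bromomethyl)dimethylsilyl ether A2 of (R)-1-methylcyclopent-2-en-1-ol. Its silicon-tethered radical adds to C7a (5-exo), and the C3a radical is trapped by tert-butyl isocyanide to give the cis-fused siloxane nitrile A3.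
- Merits: C1 comes from the chiral pool with a certain absolute configuration, the tether forces the C1 oxygen and C7 onto the same face, and the nitrile is C4 at the right oxidation level. In this respect it is better than the chosen route, whose step 3 depends on facial selectivity at a flexible cyclopentanone.
- Weak points: the intermolecular isocyanide trapping of a secondary radical competes with hydrogen transfer. A3 is also still far from a ring B precursor; it needs siloxane oxidation, activation of C7, protection of C1–OH, conversion of the nitrile to the ketone, malonate alkylation and iodomethylation, several operations more than the six steps that lead to 10. It also offers nothing for ring B or the spiro centre.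
- What the chosen plan sets against the safer C1: a shorter, catalytic entry, separable C1 epimers and a reordered fallback.

**Alternative 2:** ring A is cut at C2'–C3' and the strategic step is the Dieckmann closure of the triketone lactone A4, whose polyanion attacks the lactone carbonyl through C3' and gives the bis-desprenyl compound A5 (the same compound as 20).
- Merits: one step closes ring A, frees the C4 hydroxyl and turns the lactone stereochemistry into the spiro configuration; the product is one operation from the target.
- Weak points: as a plan it presupposes the lactone with C4 and C6 already set and says nothing about how ring B is made. The polyanion also has an aldol pathway open (side-chain α-carbon onto the C6' ketone).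
- Comparison: this road is not in conflict with the chosen one, which uses the same closure as step 11, and for the end game the two are equal. What the chosen plan adds is the origin of the lactone: it is formed in the step that closes ring B.

**Alternative 3:** ring C is cut at C1–C7a. (R)-Limonene A6 would be cleaved to (R)-3-isopropenyl-6-oxoheptanal A7, and an enamine of the aldehyde would add to the methyl ketone to give (1S,2R,5R)-2-hydroxy-2-methyl-5-(prop-1-en-2-yl)cyclopentane-1-carbaldehyde A8.
- Merits: C3a is bought, the isopropenyl group is already the masked C4 ketone, and no asymmetric catalyst or methylenemalonate is needed. In cost and certainty of absolute configuration it is better than step 2 of the chosen route.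
- Weak points: a keto aldehyde of this kind has a second aldol mode (ketone α-carbon onto the aldehyde, then dehydration to an acetylcyclopentene), which is the easier one. The wanted product is a tertiary β-hydroxy aldehyde, open to retro-aldol and dehydration, and its C1 configuration rests on an untested transition state. A8 would still need a Knoevenagel condensation and a conjugate reduction to reach 7, so about five steps against three.
- What the chosen plan sets against it: each stereocentre is set by a well-understood element, and the trans arms come from a reliable trapping reaction.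

Key step: step 7

Assumption: the enol drawn for ring A (C4'–OH) is one tautomer of a rapidly equilibrating β-triketone; all tautomers are treated as the same compound.

## Route

Step 1
Reactants: 1 dimethyl malonate
Product: 2 dimethyl 2-methylidenepropanedioate (dimethyl methylenemalonate)
Conditions: (CH2O)n, Cu(OAc)2 (cat.), KOAc (cat.), AcOH, 100 °C; distil, use at once
Reagents that add atoms: formaldehyde (as paraformaldehyde), C=O
Why: Knoevenagel-type methylenation of a malonate (hydroxymethylation and loss of water); the monomer is distilled from its oligomers and used fresh because it polymerises with traces of base.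

Step 2
Reactants: 3 cyclopent-2-en-1-one; 4 isopropenylmagnesium bromide; 2 dimethyl methylenemalonate
Product: 6 dimethyl 2-{[(1S,5R)-2-oxo-5-(prop-1-en-2-yl)cyclopentyl]methyl}propanedioate (arms trans), via magnesium enolate 5 (not isolated)
Conditions: CuBr·SMe2 (5 mol%), JosiPhos-type ferrocenyl diphosphine (6 mol%), t-BuOMe, −78 °C; then 2, −78 to −40 °C
Reagents that add atoms: none
Why: Copper-catalysed asymmetric conjugate addition of a Grignard reagent to a cyclic enone, with the ligand enantiomer chosen to give R at C3a; the regiodefined enolate 5 then undergoes Michael addition to the doubly activated alkene of 2 on the face anti to the new isopropenyl group, which sets C7a trans (S).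

Step 3
Reactants: 6 keto malonate
Product: 7 dimethyl 2-{[(1S,2R,5R)-2-hydroxy-2-methyl-5-(prop-1-en-2-yl)cyclopentyl]methyl}propanedioate (OH cis to the malonylmethyl arm, methyl trans to it)
Conditions: MeLi (2.4 equiv), CeCl3 (2.4 equiv), THF, −78 °C; crude product used directly
Reagents that add atoms: methyllithium, [Li]C
Why: Organocerium 1,2-addition to a ketone; the first equivalent removes the malonate proton (the enolate shields both esters), the second attacks the cyclopentanone anti to the adjacent C7a side chain, which sets C1 (R) with the oxygen cis to the arm, and the low basicity of the cerium reagent avoids enolisation.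

Step 4
Reactants: 7 tertiary alcohol
Product: 8 dimethyl 2-{[(1S,2R,5R)-2-methyl-5-(prop-1-en-2-yl)-2-(triethylsilyloxy)cyclopentyl]methyl}propanedioate
Conditions: TESOTf, 2,6-lutidine, CH2Cl2, −78 to 0 °C
Reagents that add atoms: triethylsilyl trifluoromethanesulfonate, CC[Si](CC)(CC)OS(=O)(=O)C(F)(F)F
Why: Silylation of a tertiary alcohol with a silyl triflate and a hindered base; the ether blocks δ-lactonisation onto the malonate and removes the proton that would quench the carbanion in step 7.

Step 5
Reactants: 8 silyl ether
Product: 9 dimethyl 2-{[(1S,2R,5R)-5-acetyl-2-methyl-2-(triethylsilyloxy)cyclopentyl]methyl}propanedioate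
Conditions: O3, CH2Cl2, −78 °C; then PPh3, −78 °C to rt
Reagents that add atoms: ozone, [O-][O+]=O
Why: Ozonolysis of a 1,1-disubstituted alkene with reductive work-up gives the C4 methyl ketone; C3a, now α to a ketone, already holds the more stable trans arrangement and is not at risk.

Step 6
Reactants: 9 methyl ketone
Product: 10 dimethyl 2-{[(1S,2R,5R)-5-acetyl-2-methyl-2-(triethylsilyloxy)cyclopentyl]methyl}-2-(iodomethyl)propanedioate
Conditions: NaH (1.05 equiv), CH2I2 (5 equiv), THF, 0 to 50 °C
Reagents that add atoms: diiodomethane, ICI
Why: SN2 alkylation of a malonate anion with diiodomethane; the malonate is some ten pK units more acidic than the ketone, and the neopentyl-type product does not react a second time.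

Step 7
Reactants: 10 iodomethyl malonate
Product: 13 bridged lactone methyl ester (1R,3aR,4S,6S,7aS): trans-hydrindane with 1β-OSiEt3, 1α-Me, 4β-Me, the 4α-oxygen and the 6α-carbonyl joined as a γ-lactone (6-oxabicyclo[3.2.1]octan-7-one) and 6β-CO2Me, via alkylsamarium 11 (not isolated), via samarium alkoxide 12 (not isolated)
Conditions: SmI2 (2.5 equiv), HMPA (10 equiv), THF, −78 °C to rt
Reagents that add atoms: none
Why: SmI2 in THF/HMPA transfers two electrons to the primary C–I bond and gives the alkylsamarium 11 (trivalent samarium on C5, a β-metallo ester or homoenolate), which adds to the C4 ketone and closes ring B in the 6-exo-trig mode; the samarium alkoxide 12 then attacks the ester that is 1,3-diaxial to it in the 5-exo-trig mode, expels methoxide and closes the γ-lactone. The closest known reaction types are the samarium Barbier cyclisation of δ-iodo ketones to cyclohexanols and the SmI2 homo-Reformatsky reaction of β-halo esters with ketones, which likewise ends in a γ-lactone. C4 is set in a chair transition state that is trans-fused to ring C because the two arms on the cyclopentane are trans; one of the two esters on C6 is necessarily axial, so the C4 methyl group avoids it and goes equatorial while the C–O bond goes axial, where samarium can bridge the carbonyl oxygen and the axial ester. C6 is set by the lactonisation, since only the axial ester can reach the axial alkoxide and the equatorial one would need a boat. The step needs reduction of the iodide before the ketone and addition to the ketone faster than 3-exo attack of C5 on a neighbouring ester (1,2-ester shift); HMPA speeds the reduction of the iodide and of the intermediate radical, the ketone sits six atoms away within reach of a chelate, and the silyl ether removes the only proton that could quench 11. An alcohol epimeric at C4 cannot lactonise and would be separated as a hydroxy diester.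

Step 8
Reactants: 13 lactone methyl ester
Product: 14 lactone carboxylic acid (as 13 with 6β-CO2H; configuration unchanged)
Conditions: LiI (6 equiv), EtOAc, reflux; then cold 0.5 M HCl
Reagents that add atoms: none
Why: SN2 demethylation of a methyl ester by iodide with lithium assistance; the lactone is untouched because its alkyl oxygen is tertiary, and the resulting malonic half-acid cannot decarboxylate because the enol would sit at a bridgehead (Bredt's rule).

Step 9
Reactants: 14 lactone acid
Product: 15 lactone acid chloride (as 13 with 6β-COCl; configuration unchanged)
Conditions: 1-chloro-N,N,2-trimethylprop-1-en-1-amine, CH2Cl2, 0 °C to rt; evaporate, use crude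
Reagents that add atoms: 1-chloro-N,N,2-trimethylprop-1-en-1-amine, CC(C)=C(Cl)N(C)C
Why: Acid chloride formation with an α-chloroenamine under neutral conditions; no hydrogen chloride is set free, so the silyl ether and the lactone are preserved.

Step 10
Reactants: 15 lactone acid chloride; 16 6-methylheptane-2,4-dione
Product: 18 triketone lactone (as 13 with a 6β-(7-methyl-1,3,5-trioxooctyl) chain in place of CO2Me; configuration unchanged), via diketone dianion 17 (not isolated)
Conditions: 16 (2.2 equiv), LiN(i-Pr)2 (4.4 equiv), THF, −78 to 0 °C; then 15, −78 °C; AcOH
Reagents that add atoms: none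
Why: C-acylation of a β-diketone 1,3-dianion at its terminal carbon; the second deprotonation of 16 takes place at the methyl group, the acid chloride is far more electrophilic than the lactone at −78 °C, and the excess dianion takes up the acidic proton of the product; no bond to C6 is touched.

Step 11
Reactants: 18 triketone lactone
Product: 20 bis-desprenyl triketone diol: spiro compound of the (1R,3aR,4S,7aS)-1β,4α-dihydroxy-1α,4β-dimethyl-trans-hydrindane (C6) with 4'-hydroxy-3'-(3-methylbutanoyl)cyclohex-3'-ene-2',6'-dione, C2' on the α face, via silylated spiro triketone 19 (not isolated)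
Conditions: KOt-Bu (3 equiv), THF, 0 °C to rt; then 1 M HCl, MeOH, rt
Reagents that add atoms: none
Why: Dieckmann (intramolecular Claisen) condensation in which C3', the carbon between two ketones, attacks the lactone carbonyl (6-exo-trig) and expels the C4 alkoxide; the closure is driven by the strongly acidic cyclic β-triketone formed, the lactone carbonyl becomes C2' so the configuration fixed in step 7 becomes the spiro configuration, and acid methanolysis then removes the triethylsilyl ether.

Step 12
Reactants: 20 bis-desprenyl triketone diol
Product: 22 target CNP0198642.2 (20 with two 3-methylbut-2-enyl groups on C5'), via monoprenyl triketone 21 (not isolated)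
Conditions: prenyl bromide (2.4 equiv), NaOMe (3.2 equiv), MeOH, 0 °C to rt
Reagents that add atoms: 1-bromo-3-methylbut-2-ene (prenyl bromide), CC(C)=CCBr
Why: Double C-alkylation of a cyclic β-triketone at its only CH2 group between two carbonyls, the reaction type used for gem-diprenylation of acylphloroglucinols; the protic solvent favours carbon over oxygen, C3' is a tricarbonyl methine and does not react, the tertiary alcohols are not alkylated, and no stereocentre is formed because the two new groups are identical.

## Compound list

1 | dimethyl malonate | COC(=O)CC(=O)OC | starting material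
2 | dimethyl 2-methylidenepropanedioate | COC(=O)C(=C)C(=O)OC | intermediate
3 | cyclopent-2-en-1-one | O=C1C=CCC1 | starting material
4 | isopropenylmagnesium bromide | CC(=C)[Mg]Br | starting material
5 | bromomagnesium (R)-3-(prop-1-en-2-yl)cyclopent-1-en-1-olate | Br[Mg]OC1=C[C@@H](CC1)C(C)=C | intermediate
6 | dimethyl 2-{[(1S,5R)-2-oxo-5-(prop-1-en-2-yl)cyclopentyl]methyl}propanedioate | COC(=O)C(C(=O)OC)C[C@H]1[C@@H](CCC1=O)C(C)=C | intermediate
7 | dimethyl 2-{[(1S,2R,5R)-2-hydroxy-2-methyl-5-(prop-1-en-2-yl)cyclopentyl]methyl}propanedioate | COC(=O)C(C(=O)OC)C[C@H]1[C@@H](CC[C@@]1(C)O)C(C)=C | intermediate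
8 | dimethyl 2-{[(1S,2R,5R)-2-methyl-5-(prop-1-en-2-yl)-2-(triethylsilyloxy)cyclopentyl]methyl}propanedioate | COC(=O)C(C(=O)OC)C[C@H]1[C@@H](CC[C@@]1(C)O[Si](CC)(CC)CC)C(C)=C | intermediate
9 | dimethyl 2-{[(1S,2R,5R)-5-acetyl-2-methyl-2-(triethylsilyloxy)cyclopentyl]methyl}propanedioate | COC(=O)C(C(=O)OC)C[C@H]1[C@@H](CC[C@@]1(C)O[Si](CC)(CC)CC)C(C)=O | intermediate
10 | dimethyl 2-{[(1S,2R,5R)-5-acetyl-2-methyl-2-(triethylsilyloxy)cyclopentyl]methyl}-2-(iodomethyl)propanedioate | COC(=O)C(CI)(C(=O)OC)C[C@H]1[C@@H](CC[C@@]1(C)O[Si](CC)(CC)CC)C(C)=O | intermediate
11 | alkylsamarium from 10 (SmI2 group on C5 in place of iodine) | COC(=O)C(C[Sm](I)I)(C(=O)OC)C[C@H]1[C@@H](CC[C@@]1(C)O[Si](CC)(CC)CC)C(C)=O | intermediate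
12 | samarium alkoxide of dimethyl (1R,3aR,4S,7aS)-4-hydroxy-1,4-dimethyl-1-(triethylsilyloxy)octahydroindene-6,6-dicarboxylate | COC(=O)C1(C(=O)OC)C[C@H]2[C@@H](CC[C@@]2(C)O[Si](CC)(CC)CC)[C@@](C)(O[Sm](I)I)C1 | intermediate
13 | bridged lactone methyl ester (1R,3aR,4S,6S,7aS), 1β-OSiEt3, 6α,4α-lactone, 6β-CO2Me | COC(=O)[C@@]2(C[C@H]3[C@@H](CC[C@@]3(C)O[Si](CC)(CC)CC)[C@@](C)(O4)C2)C4=O | intermediate
14 | bridged lactone carboxylic acid (6β-CO2H) | OC(=O)[C@@]2(C[C@H]3[C@@H](CC[C@@]3(C)O[Si](CC)(CC)CC)[C@@](C)(O4)C2)C4=O | intermediate
15 | bridged lactone acid chloride (6β-COCl) | ClC(=O)[C@@]2(C[C@H]3[C@@H](CC[C@@]3(C)O[Si](CC)(CC)CC)[C@@](C)(O4)C2)C4=O | intermediate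
16 | 6-methylheptane-2,4-dione | CC(C)CC(=O)CC(C)=O | starting material
17 | dilithium 1,3-dianion of 16 (bis-enolate, terminal CH2) | C=C(O[Li])C=C(O[Li])CC(C)C | intermediate
18 | triketone lactone, 6β-(7-methyl-1,3,5-trioxooctyl) | CC(C)CC(=O)CC(=O)CC(=O)[C@@]2(C[C@H]3[C@@H](CC[C@@]3(C)O[Si](CC)(CC)CC)[C@@](C)(O4)C2)C4=O | intermediate
19 | 1-O-triethylsilyl ether of 20 | CC(C)CC(=O)C1=C(O)CC(=O)[C@@]2(C[C@H]3[C@@H](CC[C@@]3(C)O[Si](CC)(CC)CC)[C@@](C)(O)C2)C1=O | intermediate
20 | bis-desprenyl triketone diol (C5' unsubstituted) | CC(C)CC(=O)C1=C(O)CC(=O)[C@@]2(C[C@H]3[C@@H](CC[C@@]3(C)O)[C@@](C)(O)C2)C1=O | intermediate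
21 | 5'-monoprenyl triketone diol (C5' enolisable, configuration not fixed) | CC(C)=CCC1C(=O)[C@@]2(C[C@H]3[C@@H](CC[C@@]3(C)O)[C@@](C)(O)C2)C(=O)C(C(=O)CC(C)C)=C1O | intermediate
22 | CNP0198642.2 | CC(C)=CCC1(CC=C(C)C)C(=O)[C@@]2(C[C@H]3[C@@H](CC[C@@]3(C)O)[C@@](C)(O)C2)C(=O)C(C(=O)CC(C)C)=C1O | target

## Step count and least certain steps

Total: 12 steps. Longest linear sequence: 12 steps (1 to 2 to 6 and on to 22); 11 steps from cyclopent-2-en-1-one 3.

**Step 7 (key step).** The carbanionic centre of 11 may attack one of its own ester carbonyls (cyclopropanolate formation and 1,2-ester shift), or be reduced to a methyl group before it reaches the ketone; reduction of the ketone first would lead to pinacol coupling. The fallback builds ring B by metathesis and lets the ring fusion choose the carboxyl group. It sets out from 8 and comes back at 14.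
- The sodium enolate of 8 is added to phenyl vinyl sulfoxide to give the sulfoxide adduct F1, and thermal sulfoxide elimination (toluene, 110 °C) gives the vinyl malonate F2.
- Ring-closing metathesis of the vinyl and isopropenyl groups (second-generation Grubbs catalyst) gives the cyclohexene diester F3 with the C4=C5 double bond.
- Saponification (LiOH) gives the diacid F4.
- Iodolactonisation (I2, NaHCO3) gives the iodolactone acid F5. Only the axial α-carboxyl can add to C4, so the C4 oxygen and the C6 carbonyl are placed as in 13.
- Bu3SnH removes the iodine and gives 14.

**Step 2.** Enantioselectivity may be poor because an alkenyl Grignard reagent and a small flat enone are at the edge of the catalyst's scope, and the malonate enolate formed in the trapping may start anionic oligomerisation of 2. The fallback replaces catalyst control by substrate control. It sets out from 4 and 2 and comes back at 6.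
- Copper-mediated addition of 4 to purchased (S)-4-(tert-butyldimethylsilyloxy)cyclopent-2-en-1-one F6 occurs anti to the silyloxy group, and trapping with 2 gives the adduct F7.
- Acid-mediated loss of the silanol (AcOH, H2O, THF, 60 °C) gives the enone F8 without base.
- Conjugate reduction with [(Ph3P)CuH]6 gives 6.

**Step 3.** Facial selectivity may be poor: the methyl reagent must use the face that also carries the isopropenyl group, and the malonate enolate may guide it to the wrong face. The fallback changes the order so that the addition meets a bulkier arm with no acidic proton. It sets out from 6 and comes back at 10.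
- 6 is iodomethylated first (NaH, CH2I2) to give the keto iodide F9.
- MeLi/CeCl3 gives the tertiary alcohol F10.
- TESOTf gives the silyl ether F11.
- The alkene is cleaved with OsO4 (cat.) and NaIO4, which tolerate the iodide, to give 10.

**Step 10.** The dianion may attack the lactone carbonyl or react on oxygen, and the neopentyl-type acid chloride may react slowly. The fallback replaces acylation by aldol addition and oxidation. It sets out from 15 and comes back at 18.
- 15 is reduced with LiAlH(Ot-Bu)3 at −78 °C to the aldehyde F12, which cannot enolise.
- Dianion 17 adds to F12 to give the hydroxy diketone F13.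
- Dess–Martin periodinane oxidises F13 to 18.

**Step 12.** O-alkylation and incomplete second alkylation may compete with the double C-prenylation. The fallback uses π-allyl chemistry, in which O-allylation is reversible. It sets out from 20 and comes back at 22.
- Double allylation with allyl methyl carbonate and Pd(PPh3)4 gives the gem-diallyl compound F14.
- Cross-metathesis with 2-methylbut-2-ene (second-generation Grubbs catalyst) gives 22.

## Further compounds

F1 | step 7 | dimethyl 2-{[(1S,2R,5R)-2-methyl-5-(prop-1-en-2-yl)-2-(triethylsilyloxy)cyclopentyl]methyl}-2-[2-(phenylsulfinyl)ethyl]propanedioate (sulfur epimers) | COC(=O)C(CCS(=O)c1ccccc1)(C(=O)OC)C[C@H]1[C@@H](CC[C@@]1(C)O[Si](CC)(CC)CC)C(C)=C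
F2 | step 7 | dimethyl 2-ethenyl-2-{[(1S,2R,5R)-2-methyl-5-(prop-1-en-2-yl)-2-(triethylsilyloxy)cyclopentyl]methyl}propanedioate | COC(=O)C(C=C)(C(=O)OC)C[C@H]1[C@@H](CC[C@@]1(C)O[Si](CC)(CC)CC)C(C)=C
F3 | step 7 | dimethyl (1R,3aR,7aS)-1,4-dimethyl-1-(triethylsilyloxy)-1,2,3,3a,7,7a-hexahydroindene-6,6-dicarboxylate (C4=C5 alkene) | COC(=O)C1(C(=O)OC)C[C@H]2[C@@H](CC[C@@]2(C)O[Si](CC)(CC)CC)C(C)=C1
F4 | step 7 | diacid corresponding to F3 | OC(=O)C1(C(=O)O)C[C@H]2[C@@H](CC[C@@]2(C)O[Si](CC)(CC)CC)C(C)=C1
F5 | step 7 | 5β-iodo derivative of 14 (iodine trans-diaxial to the lactone oxygen) | OC(=O)[C@@]2(C[C@H]3[C@@H](CC[C@@]3(C)O[Si](CC)(CC)CC)[C@@](C)(O4)[C@@H]2I)C4=O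
F6 | step 2 | (S)-4-(tert-butyldimethylsilyloxy)cyclopent-2-en-1-one (purchased) | O=C1C=C[C@@H](O[Si](C)(C)C(C)(C)C)C1
F7 | step 2 | 4-silyloxy analogue of 6 (silyloxy trans to isopropenyl, arms trans) | COC(=O)C(C(=O)OC)C[C@H]1[C@@H]([C@@H](O[Si](C)(C)C(C)(C)C)CC1=O)C(C)=C
F8 | step 2 | dimethyl 2-{[(1S,5R)-2-oxo-5-(prop-1-en-2-yl)cyclopent-3-en-1-yl]methyl}propanedioate | COC(=O)C(C(=O)OC)C[C@H]1[C@@H](C=CC1=O)C(C)=C
F9 | step 3 | dimethyl 2-(iodomethyl)-2-{[(1S,5R)-2-oxo-5-(prop-1-en-2-yl)cyclopentyl]methyl}propanedioate | COC(=O)C(CI)(C(=O)OC)C[C@H]1[C@@H](CCC1=O)C(C)=C
F10 | step 3 | dimethyl 2-{[(1S,2R,5R)-2-hydroxy-2-methyl-5-(prop-1-en-2-yl)cyclopentyl]methyl}-2-(iodomethyl)propanedioate | COC(=O)C(CI)(C(=O)OC)C[C@H]1[C@@H](CC[C@@]1(C)O)C(C)=C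
F11 | step 3 | triethylsilyl ether of F10 | COC(=O)C(CI)(C(=O)OC)C[C@H]1[C@@H](CC[C@@]1(C)O[Si](CC)(CC)CC)C(C)=C
F12 | step 10 | bridged lactone aldehyde (6β-CHO) | O=C[C@@]2(C[C@H]3[C@@H](CC[C@@]3(C)O[Si](CC)(CC)CC)[C@@](C)(O4)C2)C4=O
F13 | step 10 | bridged lactone with 6β-(1-hydroxy-7-methyl-3,5-dioxooctyl) chain (carbinol epimers) | CC(C)CC(=O)CC(=O)CC(O)[C@@]2(C[C@H]3[C@@H](CC[C@@]3(C)O[Si](CC)(CC)CC)[C@@](C)(O4)C2)C4=O
F14 | step 12 | 5',5'-diallyl analogue of 22 | C=CCC1(CC=C)C(=O)[C@@]2(C[C@H]3[C@@H](CC[C@@]3(C)O)[C@@](C)(O)C2)C(=O)C(C(=O)CC(C)C)=C1O
A1 | alternative 1 | (R)-linalool | CC(=CCC[C@](C)(C=C)O)C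
A2 | alternative 1 | (bromomethyl)dimethylsilyl ether of (R)-1-methylcyclopent-2-en-1-ol | BrC[Si](C)(C)O[C@]1(C)CCC=C1
A3 | alternative 1 | cis-fused siloxane nitrile (nitrile on C3a trans to the ring CH2) | C1[C@H]2[C@@H](CC[C@@]2(C)O[Si]1(C)C)C#N
A4 | alternative 2 | triketone lactone with free C1 hydroxyl (18 without the silyl group) | CC(C)CC(=O)CC(=O)CC(=O)[C@@]2(C[C@H]3[C@@H](CC[C@@]3(C)O)[C@@](C)(O4)C2)C4=O
A5 | alternative 2 | bis-desprenyl triketone diol (identical with 20) | CC(C)CC(=O)C1=C(O)CC(=O)[C@@]2(C[C@H]3[C@@H](CC[C@@]3(C)O)[C@@](C)(O)C2)C1=O
A6 | alternative 3 | (R)-limonene | CC1=CC[C@@H](CC1)C(C)=C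
A7 | alternative 3 | (R)-3-isopropenyl-6-oxoheptanal | O=CC[C@@H](CCC(C)=O)C(C)=C
A8 | alternative 3 | (1S,2R,5R)-2-hydroxy-2-methyl-5-(prop-1-en-2-yl)cyclopentane-1-carbaldehyde | O=C[C@H]1[C@@H](CC[C@@]1(C)O)C(C)=C
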